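Ring C is disconnected at C2–C3 and C4–C4a. C2, O1 and ring A then form an O-aryl oxocarbenium ion and C3–C4 a ketene acetal. The feature exploited is the symmetric 3,4,5-trimethoxyphenoxy ring A: its two equivalent ortho carbons, each activated by three oxygens, can capture a cation at C4. One operation thus builds both bonds, ring C, the C2 stereocentre and C4 at the ketone level. The precursor is the racemic O-aryl acetal of O-benzylvanillin that carries acetate, not methoxide, as second group, because an aryl methyl acetal ionises by loss of the aryloxide, whereas acetate leaves first and leaves only the O-aryl cation.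

Key step: step 3

Labels: flavanone numbering (O1, C2, C3, C4, C4a, C5–C8, C8a). Ring A is the benzo ring, ring B the 2-aryl group and ring C the pyranone ring.

Assumption: the sense of induction of the chiral acid cannot be predicted, so the antipode that delivers 2S in a test run is the one used (both antipodes are made from (R)- or (S)-BINOL).

Step 1
Reactants: 1 4-benzyloxy-3-methoxybenzoic acid; 2 3,4,5-trimethoxyphenol
Product: 3 3,4,5-trimethoxyphenyl 4-benzyloxy-3-methoxybenzoate
Conditions: DCC, DMAP (cat.), CH2Cl2, 0 °C to rt
Reagents that add atoms: none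
Why: Steglich esterification, in which DCC activates the acid as its O-acylisourea and DMAP passes the acyl group to the phenol oxygen; no stereocentre is formed.

Step 2
Reactants: 3 3,4,5-trimethoxyphenyl 4-benzyloxy-3-methoxybenzoate
Product: 5 rac-(4-benzyloxy-3-methoxyphenyl)(3,4,5-trimethoxyphenoxy)methyl acetate, via aluminium hemiacetal alkoxide 4 (not isolated)
Conditions: iBu2AlH (1.2 equiv), CH2Cl2, −78 °C; then pyridine, DMAP, Ac2O, −78 to −20 °C; aq. KNaC4H4O6 (potassium sodium tartrate) work-up; short column on Et3N-deactivated silica
Reagents that add atoms: acetic anhydride, CC(=O)OC(C)=O; diisobutylaluminium hydride, CC(C)C[AlH]CC(C)C (its aluminium stays only in 4)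
Why: Reductive acetylation of a carboxylic ester, in which one hydride adds at −78 °C to give the tetrahedral aluminium alkoxide 4 and this is O-acetylated in the cold before it can collapse; the new acetal carbon is racemic, which does not matter because step 3 planarises it.

Step 3
Reactants: 5 rac-(4-benzyloxy-3-methoxyphenyl)(3,4,5-trimethoxyphenoxy)methyl acetate; 6 1,1-dimethoxyethene
Product: 9 (S)-2-(4-benzyloxy-3-methoxyphenyl)-4,4,5,6,7-pentamethoxychroman, via O-aryl oxocarbenium ion 7 (not isolated), via dimethoxycarbenium ion 8 (not isolated)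
Conditions: BINOL-derived imidodiphosphorimidate Brønsted acid (IDPi; 3,3'-aryl = 3,5-(CF3)2C6H3, N-SO2CF3; 5 mol%), 6 (2.5 equiv, slow addition), toluene, −78 °C, anhydrous; Et3N quench at −78 °C
Reagents that add atoms: none
Why: Proposed new method: the chiral acid, directly or through the MeC(OMe)2+ ion it forms with 6, takes acetate from 5, and because acetate is a much better nucleofuge and a much poorer donor than the aryloxy group only the O-aryl oxocarbenium ion 7 arises, paired with the confined chiral anion. The nucleophilic CH2 of 6 adds to C2 of 7 (C2–C3 bond), the dimethoxycarbenium ion 8 so formed alkylates an ortho carbon of ring A (C4–C4a bond), and loss of the arenium proton returns the acid. The closest known reaction types are the SnCl4-promoted oxa-Povarov annulation of aryl oxocarbenium ions with alkenes and the chiral-anion-directed addition of silyl ketene acetals to oxocarbenium ions made from alpha-acetoxy or alpha-chloro ethers; what is new is the unsilylated ketene acetal, the Friedel–Crafts termination and asymmetric induction on an acyclic O-aryl cation. Ring C closes by an intramolecular Friedel–Crafts alkylation through a six-membered transition state, 6-exo-trig at C4 since the C=O+ bond of 8 stays outside the new ring. C2, the only stereocentre, is set in the C2–C3 bond formation by the chiral counteranion, which shields one face of planar 7, and it is not touched by the ring closure. Regioselectivity is secured by the symmetry of ring A (both ortho carbons identical, each ortho or para to three oxygen donors), and the second equivalent of 6 removes acetic acid as methyl acetate so that acetate can neither return to C2 nor demethylate 8.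

Step 4
Reactants: 9 (S)-2-(4-benzyloxy-3-methoxyphenyl)-4,4,5,6,7-pentamethoxychroman
Product: 10 (S)-2-(4-benzyloxy-3-methoxyphenyl)-5,6,7-trimethoxychroman-4-one
Conditions: PPTS (10 mol%), acetone/H2O 10:1, 0 °C to rt
Reagents that add atoms: water, O
Why: Acid-catalysed ketal hydrolysis, which needs only a pyridinium-buffered medium because the C4 cation is benzylic to the electron-rich ring A, so the C2–O1 bond stays closed and the C2 configuration is kept.

Step 5
Reactants: 10 (S)-2-(4-benzyloxy-3-methoxyphenyl)-5,6,7-trimethoxychroman-4-one
Product: 11 agecorynin E, (S)-2-(4-hydroxy-3-methoxyphenyl)-5,6,7-trimethoxychroman-4-one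
Conditions: H2 (1 atm), 10% Pd/C, EtOAc, rt, stopped at one equivalent of H2
Reagents that add atoms: none
Why: Catalytic hydrogenolysis of an aryl benzyl ether under neutral conditions, which is faster than reduction of the aryl ketone or cleavage of the secondary C2–O1 bond and avoids the base that would racemise a 4'-hydroxyflavanone by retro-oxa-Michael ring opening.

Compound list
1 | 4-benzyloxy-3-methoxybenzoic acid | COc1cc(C(=O)O)ccc1OCc1ccccc1 | starting material
2 | 3,4,5-trimethoxyphenol | COc1cc(O)cc(OC)c1OC | starting material
3 | 3,4,5-trimethoxyphenyl 4-benzyloxy-3-methoxybenzoate | COc1cc(C(=O)Oc2cc(OC)c(OC)c(OC)c2)ccc1OCc1ccccc1 | intermediate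
4 | diisobutylaluminium alkoxide of the hemiacetal (4-benzyloxy-3-methoxyphenyl)(3,4,5-trimethoxyphenoxy)methanol, racemic | COc1cc(C(O[Al](CC(C)C)CC(C)C)Oc2cc(OC)c(OC)c(OC)c2)ccc1OCc1ccccc1 | intermediate
5 | rac-(4-benzyloxy-3-methoxyphenyl)(3,4,5-trimethoxyphenoxy)methyl acetate | COc1cc(C(OC(C)=O)Oc2cc(OC)c(OC)c(OC)c2)ccc1OCc1ccccc1 | intermediate
6 | 1,1-dimethoxyethene | C=C(OC)OC | starting material
7 | (4-benzyloxy-3-methoxybenzylidene)(3,4,5-trimethoxyphenyl)oxonium ion, ion pair with the chiral anion | COc1cc(C=[O+]c2cc(OC)c(OC)c(OC)c2)ccc1OCc1ccccc1 | intermediate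
8 | (S)-3-(4-benzyloxy-3-methoxyphenyl)-1,1-dimethoxy-3-(3,4,5-trimethoxyphenoxy)propan-1-ylium ion, ion pair with the chiral anion | COc1cc([C@H](CC(OC)=[O+]C)Oc2cc(OC)c(OC)c(OC)c2)ccc1OCc1ccccc1 | intermediate
9 | (S)-2-(4-benzyloxy-3-methoxyphenyl)-4,4,5,6,7-pentamethoxychroman | COc1cc([C@@H]2CC(OC)(OC)c3c(cc(OC)c(OC)c3OC)O2)ccc1OCc1ccccc1 | intermediate
10 | (S)-2-(4-benzyloxy-3-methoxyphenyl)-5,6,7-trimethoxychroman-4-one | COc1cc([C@@H]2CC(=O)c3c(cc(OC)c(OC)c3OC)O2)ccc1OCc1ccccc1 | intermediate
11 | agecorynin E, (S)-2-(4-hydroxy-3-methoxyphenyl)-5,6,7-trimethoxychroman-4-one | COc1cc([C@@H]2CC(=O)c3c(cc(OC)c(OC)c3OC)O2)ccc1O | target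

Total step count: 5
Longest linear sequence: 5 steps (1 or 2 to 11)

Steps most likely to fail

1. Step 3.
- Possible failures:
  - The dimethoxycarbenium ion may be intercepted before ring closure, by demethylation down to the open-chain ester level or by proton loss.
  - The acid may start oligomerisation of the ketene acetal.
  - Facial selectivity on an acyclic, strongly stabilised cation may be poor.
  - Reversible acid-induced opening of the benzylic C2–O1 bond may erode the enantiomeric purity.
- Fallback (known chemistry only): it sets out from 2 and rejoins the route at 10.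
  - Compound 2 is C-acetylated ortho to the hydroxyl group (AcOH, BF3·OEt2, 85 °C, Friedel–Crafts acylation) to 1-(6-hydroxy-2,3,4-trimethoxyphenyl)ethanone F1.
  - Condensation with N,N-dimethylformamide dimethyl acetal gives (E)-3-(dimethylamino)-1-(6-hydroxy-2,3,4-trimethoxyphenyl)prop-2-en-1-one F2.
  - Aqueous HCl in CH2Cl2 cyclises this to 5,6,7-trimethoxychromen-4-one F3.
  - Asymmetric conjugate addition of commercial [4-(benzyloxy)-3-methoxyphenyl]boronic acid to F3 should give 10. The conditions are Pd(OCOCF3)2, the t-BuPyOx ligand antipode that gives 2S, NH4PF6, H2O, ClCH2CH2Cl, 60 °C. This reaction type is established for chromones.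

2. Step 2.
- Possible failures:
  - The tetrahedral aluminium alkoxide may collapse with loss of aryloxide before it is acetylated, and over-reduction would follow.
  - The labile acyloxy acetal may ionise during purification.
- Fallback: it sets out from 2 and rejoins the route at 9. It installs a different nucleofuge by substitution instead of reduction.
  - Commercial O-benzylvanillin, 1H-benzotriazole and SOCl2 (toluene, rt) give 1-[(4-benzyloxy-3-methoxyphenyl)chloromethyl]-1H-benzotriazole F4.
  - Compound 2 is deprotonated with NaH in THF/DMF to sodium 3,4,5-trimethoxyphenoxide F5.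
  - F5 displaces the chloride of F4 to give rac-1-[(4-benzyloxy-3-methoxyphenyl)(3,4,5-trimethoxyphenoxy)methyl]-1H-benzotriazole F6.
  - F6 takes the place of 5 in step 3. N-protonated benzotriazole leaves and the aryloxy group stays, so 7 and 8 are passed and 9 is reached.

3. Step 5.
- Possible failures:
  - The aryl ketone may be over-reduced, or the benzylic C2–O1 bond may be opened by hydrogenolysis on palladium.
  - The free 4'-hydroxyflavanone may ring-open and racemise on the catalyst surface.
- Fallback: it sets out from 9 and rejoins the route at 11. It reverses the order of the two unmaskings, so that no ketone is present during hydrogenation.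
  - Compound 9 is hydrogenolysed (H2, 10% Pd/C, EtOAc over solid NaHCO3) to (S)-2-methoxy-4-(4,4,5,6,7-pentamethoxychroman-2-yl)phenol F7.
  - The ketal of F7 is then hydrolysed with PPTS in aqueous acetone to 11.

Further compounds
F1 | step 3 | 1-(6-hydroxy-2,3,4-trimethoxyphenyl)ethanone | CC(=O)c1c(O)cc(OC)c(OC)c1OC
F2 | step 3 | (E)-3-(dimethylamino)-1-(6-hydroxy-2,3,4-trimethoxyphenyl)prop-2-en-1-one | CN(C)/C=C/C(=O)c1c(O)cc(OC)c(OC)c1OC
F3 | step 3 | 5,6,7-trimethoxychromen-4-one | COc1cc2occc(=O)c2c(OC)c1OC
F4 | step 2 | 1-[(4-benzyloxy-3-methoxyphenyl)chloromethyl]-1H-benzotriazole (racemic) | COc1cc(C(Cl)n2nnc3ccccc32)ccc1OCc1ccccc1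
F5 | step 2 | sodium 3,4,5-trimethoxyphenoxide | COc1cc([O-])cc(OC)c1OC.[Na+]
F6 | step 2 | rac-1-[(4-benzyloxy-3-methoxyphenyl)(3,4,5-trimethoxyphenoxy)methyl]-1H-benzotriazole | COc1cc(C(Oc2cc(OC)c(OC)c(OC)c2)n2nnc3ccccc32)ccc1OCc1ccccc1
F7 | step 5 | (S)-2-methoxy-4-(4,4,5,6,7-pentamethoxychroman-2-yl)phenol | COc1cc([C@@H]2CC(OC)(OC)c3c(cc(OC)c(OC)c3OC)O2)ccc1O
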